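The C1(O)–C2H2–C3(Br) segment of the cyclohexene ring is treated as a masked β-bromo ketone whose methylene C2 is the apex of a cyclopropanol fused onto a cyclopentene that already holds C1 and C3–C6. One-electron oxidation of this 1-siloxybicyclo[3.1.0]hex-2-ene with FeBr3 breaks the ring-fusion bond C1–C3. In one operation the five-membered ring becomes the six-membered enone and the neopentylic C3–Br bond beside quaternary C4 is made by radical bromine transfer. The precursor carries the side chain as its C7 (R)-silyl ether with C8–Cl in place. The C7 centre comes from a CBS reduction; reduction, acetylation and invertive bromination at C7 finish the route.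

Key step: step 8

Remarks on the chemistry:
- Atom labels C1–C8 in the text are those of the target: ring C1 = CHOAc, C2 = CH2, C3 = CHBr, C4 = CMe2, C5=C6; side chain C7 = CHBr, C8 = CH2Cl. Compound names carry their own locants.
- The target is (1R,5S)-5-bromo-2-[(1S)-1-bromo-2-chloroethyl]-4,4-dimethylcyclohex-2-en-1-yl acetate, with the C1 acetate and the C3 bromine cis.
- Compound 14 is assumed to be used as the mixture of its two cis-fused diastereomers.
- (R)-Me-CBS stands for (3aR)-1-methyl-3,3-diphenyltetrahydro-1H,3H-pyrrolo[1,2-c][1,3,2]oxazaborole, C18H20BNO.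

Step 1
Reactants: 1 4,4-dimethylcyclopent-2-en-1-one
Product: 3 2-bromo-4,4-dimethylcyclopent-2-en-1-one, via trans-2,3-dibromo ketone 2 (not isolated)
Conditions: Br2, CH2Cl2, 0 °C; then Et3N, 0 °C → rt
Reagents that add atoms: bromine, BrBr
Why: Anti addition of bromine to the enone followed by amine-induced E1cB loss of HBr (deprotonation at C6, loss of the C5 bromide) is the standard α-bromination of a cycloalkenone and leaves no stereocentre.

Step 2
Reactants: 3 2-bromo-4,4-dimethylcyclopent-2-en-1-one
Product: 4 6-bromo-8,8-dimethyl-1,4-dioxaspiro[4.4]non-6-ene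
Conditions: HOCH2CH2OH, p-toluenesulfonic acid monohydrate (cat.), benzene, reflux, Dean–Stark
Reagents that add atoms: ethylene glycol, OCCO
Why: Acid-catalysed ketalisation with azeotropic removal of water masks the C1 carbonyl for the organolithium step, and the double bond cannot migrate because C4 carries no hydrogen.

Step 3
Reactants: 4 6-bromo-8,8-dimethyl-1,4-dioxaspiro[4.4]non-6-ene; 5 2-chloro-N-methoxy-N-methylacetamide
Product: 8 2-chloro-1-(8,8-dimethyl-1,4-dioxaspiro[4.4]non-6-en-6-yl)ethan-1-one, via alkenyllithium 6 (not isolated), via lithium hemiaminal alkoxide 7 (not isolated)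
Conditions: n-BuLi, THF, −78 °C; then 5, −78 °C; sat. aq. NH4Cl
Reagents that add atoms: none
Why: Bromine–lithium exchange gives the α-keto vinyl anion equivalent at C6, and its acylation stops at the chloromethyl ketone because the chelated tetrahedral adduct 7 survives until the quench (Weinreb ketone synthesis).

Step 4
Reactants: 8 2-chloro-1-(8,8-dimethyl-1,4-dioxaspiro[4.4]non-6-en-6-yl)ethan-1-one
Product: 10 2-[(1R)-2-chloro-1-hydroxyethyl]-4,4-dimethylcyclopent-2-en-1-one, via ketal chlorohydrin 9 (not isolated)
Conditions: (R)-Me-CBS oxazaborolidine (C18H20BNO, 10 mol%), BH3·SMe2 (0.6 equiv), THF, −20 °C; MeOH; then 1 M HCl, THF, rt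
Reagents that add atoms: water, O
Why: In this Corey–Bakshi–Shibata reduction of an achiral ketone the α-branched alkenyl group acts as the large and CH2Cl as the small substituent, so the (R)-catalyst should deliver hydride to the face that gives the (R)-chlorohydrin at C7 (the same sense as with aryl chloromethyl ketones), and the acidic work-up hydrolyses the allylic dioxolane to the enone.

Step 5
Reactants: 10 2-[(1R)-2-chloro-1-hydroxyethyl]-4,4-dimethylcyclopent-2-en-1-one
Product: 11 2-[(1R)-1-{[tert-butyl(dimethyl)silyl]oxy}-2-chloroethyl]-4,4-dimethylcyclopent-2-en-1-one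
Conditions: TBSOTf, 2,6-lutidine, CH2Cl2, −78 → 0 °C
Reagents that add atoms: tert-butyldimethylsilyl trifluoromethanesulfonate, CC(C)(C)[Si](C)(C)OS(=O)(=O)C(F)(F)F
Why: Silylation of the hindered secondary alcohol with the silyl triflate and a hindered pyridine base involves no alkoxide, so the chlorohydrin cannot close to an epoxide, the enone is not enolised and C7 keeps its configuration.

Step 6
Reactants: 11 2-[(1R)-1-{[tert-butyl(dimethyl)silyl]oxy}-2-chloroethyl]-4,4-dimethylcyclopent-2-en-1-one
Product: 12 tert-butyl{(1R)-2-chloro-1-[3,3-dimethyl-5-(trimethylsilyloxy)cyclopenta-1,4-dien-1-yl]ethoxy}dimethylsilane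
Conditions: Me3SiOTf, Et3N, CH2Cl2, 0 °C; non-aqueous work-up, used crude
Reagents that add atoms: trimethylsilyl trifluoromethanesulfonate, C[Si](C)(C)OS(=O)(=O)C(F)(F)F
Why: Soft enolisation can only remove a C3 proton (C4 is quaternary, C6 is sp2), so a single cross-conjugated silyl dienol ether should form, without a free enolate that could attack the C8 chloride and as a 5,5-disubstituted cyclopentadiene that cannot undergo hydrogen shifts.

Step 7
Reactants: 12 tert-butyl{(1R)-2-chloro-1-[3,3-dimethyl-5-(trimethylsilyloxy)cyclopenta-1,4-dien-1-yl]ethoxy}dimethylsilane; 13 diiodomethane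
Product: 14 tert-butyl{(1R)-2-chloro-1-[(1S,5R)-4,4-dimethyl-1-(trimethylsilyloxy)bicyclo[3.1.0]hex-2-en-2-yl]ethoxy}dimethylsilane (obtained together with its (1R,5S) ring-fusion diastereomer)
Conditions: Et2Zn, CH2I2, CH2Cl2, 0 °C → rt; pyridine quench, filtration through Et3N-deactivated silica
Reagents that add atoms: none
Why: In this Furukawa-modified Simmons–Smith cyclopropanation the electrophilic zinc carbenoid should add to the electron-rich silyl enol ether bond C1=C3 and not to the hindered, non-oxygenated C5=C6 bond; the ring fusion is necessarily cis, and both facial diastereomers are carried on because C1 and C3 lose their configuration in step 8.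

Step 8
Reactants: 14 tert-butyl{(1R)-2-chloro-1-[(1S,5R)-4,4-dimethyl-1-(trimethylsilyloxy)bicyclo[3.1.0]hex-2-en-2-yl]ethoxy}dimethylsilane (both cis-fused diastereomers)
Product: 15 (5S)-5-bromo-2-[(1R)-1-{[tert-butyl(dimethyl)silyl]oxy}-2-chloroethyl]-4,4-dimethylcyclohex-2-en-1-one
Conditions: FeBr3 (2.5 equiv), DMF, 0 °C; cold 0.5 M HCl work-up; fast chromatography on deactivated silica
Reagents that add atoms: iron tribromide, Br[Fe](Br)Br
Why: FeBr3 strips the labile Me3Si group as Me3SiBr to give a trivalent iron cyclopropoxide, inner-sphere electron transfer then gives divalent iron and an oxygen-centred radical at C1, and β-scission of the ring-fusion bond C1–C3 turns C1 into the enone carbonyl and leaves a secondary radical at C3 that takes bromine from a second FeBr3 by ligand transfer. The closest known reaction type is the FeCl3/DMF ring expansion of 1-siloxybicyclo[n.1.0]alkanes to 3-chlorocycloalkanones, supported by the silver-catalysed radical ring-opening bromination of cyclopropanols. The six-membered ring is not closed by a new bond but arises when the bond shared by the three- and five-membered rings breaks, formally the reverse of a 3-exo-trig closure of the C3 radical onto the C1 carbonyl. The new stereocentre C3 comes from a planar radical with one C4 methyl on each face and far from C7, so no element controls it: both C3 epimers are expected, and because C7 is already (R) they are diastereomers from which the (5S) compound 15 is separated. The step needs cleavage of the fusion bond and not of C1–C2, which the secondary over primary radical secures, and bromine transfer faster than a 1,2-vinyl shift of the homoallylic C3 radical or loss of HBr from the product, which excess FeBr3 at 0 °C and a cold acidic work-up secure. The TBS ether, the primary chloride and the C5=C6 bond take no part.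

Step 9
Reactants: 15 (5S)-5-bromo-2-[(1R)-1-{[tert-butyl(dimethyl)silyl]oxy}-2-chloroethyl]-4,4-dimethylcyclohex-2-en-1-one
Product: 16 (1R,5S)-5-bromo-2-[(1R)-1-{[tert-butyl(dimethyl)silyl]oxy}-2-chloroethyl]-4,4-dimethylcyclohex-2-en-1-ol
Conditions: NaBH4, CeCl3·7H2O, MeOH, −78 °C
Reagents that add atoms: none
Why: Luche reduction gives clean 1,2-reduction with low basicity, and hydride should add to the carbonyl face opposite the C3 bromine (pseudo-axial attack on the half-chair, as in the reduction of carvone to cis-carveol), which sets C1 as (R) with the hydroxyl cis to bromine, while the low temperature suppresses loss of HBr.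

Step 10
Reactants: 16 (1R,5S)-5-bromo-2-[(1R)-1-{[tert-butyl(dimethyl)silyl]oxy}-2-chloroethyl]-4,4-dimethylcyclohex-2-en-1-ol
Product: 17 (1R,5S)-5-bromo-2-[(1R)-1-{[tert-butyl(dimethyl)silyl]oxy}-2-chloroethyl]-4,4-dimethylcyclohex-2-en-1-yl acetate
Conditions: Ac2O, pyridine, 4-(dimethylamino)pyridine (cat.), CH2Cl2, 0 °C → rt
Reagents that add atoms: acetic anhydride, CC(=O)OC(C)=O
Why: Nucleophilic-catalysed O-acylation of the only free hydroxyl proceeds with retention at C1 and under conditions too mild to eliminate the secondary bromide or displace the chloride.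

Step 11
Reactants: 17 (1R,5S)-5-bromo-2-[(1R)-1-{[tert-butyl(dimethyl)silyl]oxy}-2-chloroethyl]-4,4-dimethylcyclohex-2-en-1-yl acetate
Product: 18 (1R,5S)-5-bromo-2-[(1R)-2-chloro-1-hydroxyethyl]-4,4-dimethylcyclohex-2-en-1-yl acetate
Conditions: HF·pyridine, pyridine, THF, 0 °C → rt
Reagents that add atoms: none
Why: Buffered, weakly acidic fluoride cleaves the Si–O bond without forming an alkoxide, so the chlorohydrin cannot close to an epoxide, the acetate should not migrate to the C7 oxygen and the secondary bromide is not eliminated.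

Step 12
Reactants: 18 (1R,5S)-5-bromo-2-[(1R)-2-chloro-1-hydroxyethyl]-4,4-dimethylcyclohex-2-en-1-yl acetate
Product: 19 (1R,5S)-5-bromo-2-[(1S)-1-bromo-2-chloroethyl]-4,4-dimethylcyclohex-2-en-1-yl acetate
Conditions: PPh3, CBr4, CH2Cl2, 0 °C
Reagents that add atoms: tetrabromomethane, BrC(Br)(Br)Br
Why: In this Appel reaction bromide displaces the C7 alkoxyphosphonium ion by SN2 with inversion, turning the (R)-alcohol into the (S)-bromide, while the electron-withdrawing C8 chlorine disfavours ionisation and quaternary C4 blocks SN2′ attack at C5.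

Compound list
1 | 4,4-dimethylcyclopent-2-en-1-one | O=C1CC(C)(C)C=C1 | starting material
2 | trans-2,3-dibromo-4,4-dimethylcyclopentan-1-one (racemic; one enantiomer drawn) | O=C1CC(C)(C)[C@@H](Br)[C@@H]1Br | intermediate (not isolated)
3 | 2-bromo-4,4-dimethylcyclopent-2-en-1-one | O=C1CC(C)(C)C=C1Br | intermediate
4 | 6-bromo-8,8-dimethyl-1,4-dioxaspiro[4.4]non-6-ene | CC1(C)CC2(OCCO2)C(Br)=C1 | intermediate
5 | 2-chloro-N-methoxy-N-methylacetamide | CON(C)C(=O)CCl | starting material
6 | (8,8-dimethyl-1,4-dioxaspiro[4.4]non-6-en-6-yl)lithium | CC1(C)CC2(OCCO2)C([Li])=C1 | intermediate (not isolated)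
7 | lithium 2-chloro-1-(8,8-dimethyl-1,4-dioxaspiro[4.4]non-6-en-6-yl)-1-[methoxy(methyl)amino]ethan-1-olate (racemic) | CC1(C)CC2(OCCO2)C(=C1)C(O[Li])(CCl)N(C)OC | intermediate (not isolated)
8 | 2-chloro-1-(8,8-dimethyl-1,4-dioxaspiro[4.4]non-6-en-6-yl)ethan-1-one | CC1(C)CC2(OCCO2)C(=C1)C(=O)CCl | intermediate
9 | (1R)-2-chloro-1-(8,8-dimethyl-1,4-dioxaspiro[4.4]non-6-en-6-yl)ethan-1-ol | CC1(C)CC2(OCCO2)C(=C1)[C@@H](O)CCl | intermediate (not isolated)
10 | 2-[(1R)-2-chloro-1-hydroxyethyl]-4,4-dimethylcyclopent-2-en-1-one | O=C1CC(C)(C)C=C1[C@@H](O)CCl | intermediate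
11 | 2-[(1R)-1-{[tert-butyl(dimethyl)silyl]oxy}-2-chloroethyl]-4,4-dimethylcyclopent-2-en-1-one | O=C1CC(C)(C)C=C1[C@@H](O[Si](C)(C)C(C)(C)C)CCl | intermediate
12 | tert-butyl{(1R)-2-chloro-1-[3,3-dimethyl-5-(trimethylsilyloxy)cyclopenta-1,4-dien-1-yl]ethoxy}dimethylsilane | C[Si](C)(C)OC1=CC(C)(C)C=C1[C@@H](O[Si](C)(C)C(C)(C)C)CCl | intermediate
13 | diiodomethane | ICI | starting material
14 | tert-butyl{(1R)-2-chloro-1-[(1S,5R)-4,4-dimethyl-1-(trimethylsilyloxy)bicyclo[3.1.0]hex-2-en-2-yl]ethoxy}dimethylsilane (drawn; its (1R,5S) cis-fused diastereomer is used alongside) | C[Si](C)(C)O[C@@]12C[C@@H]1C(C)(C)C=C2[C@@H](O[Si](C)(C)C(C)(C)C)CCl | intermediate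
15 | (5S)-5-bromo-2-[(1R)-1-{[tert-butyl(dimethyl)silyl]oxy}-2-chloroethyl]-4,4-dimethylcyclohex-2-en-1-one | O=C1C[C@H](Br)C(C)(C)C=C1[C@@H](O[Si](C)(C)C(C)(C)C)CCl | intermediate
16 | (1R,5S)-5-bromo-2-[(1R)-1-{[tert-butyl(dimethyl)silyl]oxy}-2-chloroethyl]-4,4-dimethylcyclohex-2-en-1-ol | O[C@@H]1C[C@H](Br)C(C)(C)C=C1[C@@H](O[Si](C)(C)C(C)(C)C)CCl | intermediate
17 | (1R,5S)-5-bromo-2-[(1R)-1-{[tert-butyl(dimethyl)silyl]oxy}-2-chloroethyl]-4,4-dimethylcyclohex-2-en-1-yl acetate | CC(=O)O[C@@H]1C[C@H](Br)C(C)(C)C=C1[C@@H](O[Si](C)(C)C(C)(C)C)CCl | intermediate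
18 | (1R,5S)-5-bromo-2-[(1R)-2-chloro-1-hydroxyethyl]-4,4-dimethylcyclohex-2-en-1-yl acetate | CC(=O)O[C@@H]1C[C@H](Br)C(C)(C)C=C1[C@@H](O)CCl | intermediate
19 | (1R,5S)-5-bromo-2-[(1S)-1-bromo-2-chloroethyl]-4,4-dimethylcyclohex-2-en-1-yl acetate | CC(=O)O[C@@H]1C[C@H](Br)C(C)(C)C=C1[C@H](Br)CCl | target

Total step count: 12. Longest linear sequence: 12 steps (1 → 19).

Steps most likely to fail

Step 8. Bromine transfer to the planar C3 radical is unselective, which halves the throughput, and the β-bromo enone may lose HBr during work-up or chromatography, so too little of the (5S)-epimer may be isolated. The fallback sets out from 14 and returns at 15. The ring expansion is run with FeCl3 in DMF at 0 °C to rt, which should give the more robust 5-chloro enone F1 as an epimer mixture of no consequence. Et3N in CH2Cl2 then removes HCl to give the cross-conjugated dienone F2. Anhydrous HBr in CH2Cl2 at −40 °C should add bromide to the unsubstituted, less hindered enone arm and give 15 together with the (5R)-epimer F3. After separation, F3 is returned to F2 with Et3N and resubmitted, so that material converges on 15. The C3–Br bond is then made by reversible polar conjugate addition instead of radical transfer.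

Step 9. Hydride may be delivered to the wrong carbonyl face, because the C7 silyl ether on the neighbouring carbon can oppose the ring bias, and methoxide may induce loss of HBr. The fallback sets out from 15 and returns at 17. Whatever alcohol mixture the reduction gives is separated, and the cis alcohol 16 goes on as planned. The (1S,5S)-trans alcohol F4 is esterified under Mitsunobu conditions (AcOH, PPh3, diisopropyl azodicarboxylate, toluene, 0 °C), which inverts C1 and gives acetate 17 directly. Control at C1 is thereby moved from the reduction to an SN2 displacement, with SN2′ attack at C5 blocked by quaternary C4.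

Step 12. The allylic alkoxyphosphonium ion may ionise in part, or the C1 acetate or C8 chlorine may participate, with loss of configuration at C7, halogen scrambling or diene formation. The fallback sets out from 18 and returns at 19. Mesylation (MsCl, Et3N, CH2Cl2, −20 °C) gives the C7 mesylate F5, and LiBr in acetone at 0 °C to rt displaces it. This is an SN2 substitution on an isolated sulfonate that proceeds with inversion and involves no phosphonium species.

Further compounds
F1 | step 8 | (5RS)-2-[(1R)-1-{[tert-butyl(dimethyl)silyl]oxy}-2-chloroethyl]-5-chloro-4,4-dimethylcyclohex-2-en-1-one | O=C1CC(Cl)C(C)(C)C=C1[C@@H](O[Si](C)(C)C(C)(C)C)CCl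
F2 | step 8 | 2-[(1R)-1-{[tert-butyl(dimethyl)silyl]oxy}-2-chloroethyl]-4,4-dimethylcyclohexa-2,5-dien-1-one | O=C1C=CC(C)(C)C=C1[C@@H](O[Si](C)(C)C(C)(C)C)CCl
F3 | step 8 | (5R)-5-bromo-2-[(1R)-1-{[tert-butyl(dimethyl)silyl]oxy}-2-chloroethyl]-4,4-dimethylcyclohex-2-en-1-one | O=C1C[C@@H](Br)C(C)(C)C=C1[C@@H](O[Si](C)(C)C(C)(C)C)CCl
F4 | step 9 | (1S,5S)-5-bromo-2-[(1R)-1-{[tert-butyl(dimethyl)silyl]oxy}-2-chloroethyl]-4,4-dimethylcyclohex-2-en-1-ol | O[C@H]1C[C@H](Br)C(C)(C)C=C1[C@@H](O[Si](C)(C)C(C)(C)C)CCl
F5 | step 12 | (1R,5S)-5-bromo-2-[(1R)-2-chloro-1-(methanesulfonyloxy)ethyl]-4,4-dimethylcyclohex-2-en-1-yl acetate | CC(=O)O[C@@H]1C[C@H](Br)C(C)(C)C=C1[C@@H](OS(C)(=O)=O)CCl
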